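**Plan**

1. Ring numbering used here: C1 is the ring C=O, flanked by C2 (isobutyryl) and C6 (two prenyls); C3 and C5 are the enolic C–OH carbons; C4 carries one prenyl (prenyl = 3-methylbut-2-en-1-yl).
2. The six-membered ring is a cyclic β-triketone in which oxygenated C1/C3/C5 alternate with nucleophilic C2/C4/C6, so every ring bond is a carbonyl–α-carbon (Claisen) bond. The retrosynthesis cuts C2–C3 and C5–C6 together.
3. This releases C3–C4–C5 as the mirror-symmetric prenylmalonyl dichloride and C6–C1–C2 with the side chain as a 1,3-C,C-dinucleophile.
4. The dinucleophile is a 1-amino-3-siloxy diene: the isobutyryl carbon is held as a pyrrolidine enamine and C1 as a silyl enol ether pointing to C6. This fixes C6, not the isopropyl methine, as the second nucleophilic carbon; silicon leaves in the ring-forming step and nitrogen on hydrolysis in the same flask.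
5. Forward: 3-methylbut-1-yne is acylated to an ynone, pyrrolidine is added, the α'-carbon is prenylated twice and then silylated; diethyl malonate is taken to prenylmalonyl dichloride; the only ring is closed last by a [3+3] double C-acylation.
6. Stereochemistry: the target has no stereocentre and no stereogenic double bond (C6 bears two identical prenyls, each prenyl ends in a gem-dimethyl alkene), so nothing has to be controlled.

Key step: step 9

Remark: colupulone is treated as the tautomeric set of 2-isobutyryl-4,6,6-triprenylcyclohexane-1,3,5-trione; the dienol-one drawn in the target is the tautomer it should adopt. The four numbered starting materials are catalogue chemicals.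

**Route**

Step 1
Reactants: 1 3-methylbut-1-yne; 2 N-methoxy-N-methylacetamide
Product: 3 5-methylhex-3-yn-2-one
Conditions: n-BuLi, THF, −78 °C; then 2, −78 → 0 °C; aq. NH4Cl
Reagents that add atoms: none
Why: Weinreb ketone synthesis, in which the lithium acetylide adds once to the N-methoxy-N-methylamide and the chelated tetrahedral adduct survives until the quench, so the ynone should form without over-addition.

Step 2
Reactants: 3 5-methylhex-3-yn-2-one
Product: 4 (3E)-5-methyl-4-(pyrrolidin-1-yl)hex-3-en-2-one
Conditions: pyrrolidine, EtOH, 0 °C → rt
Reagents that add atoms: pyrrolidine, C1CCNC1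
Why: Aza-Michael addition of a secondary amine to an ynone places nitrogen regiospecifically on the isopropyl-bearing β-carbon and should give the thermodynamically preferred E vinylogous amide, whose alkene geometry has no consequence later.

Step 3
Reactants: 4 (3E)-5-methyl-4-(pyrrolidin-1-yl)hex-3-en-2-one; 5 prenyl bromide (1-bromo-3-methylbut-2-ene)
Product: 6 (3E)-2,9-dimethyl-3-(pyrrolidin-1-yl)deca-3,8-dien-5-one
Conditions: LiN(iPr)2, THF, −78 °C; then 5, −78 → 0 °C
Reagents that add atoms: none
Why: Kinetic α'-enolate alkylation of a tertiary vinylogous amide (the amide analogue of the Stork–Danheiser alkylation), in which the methyl ketone and not the γ-methine on the enamine carbon is deprotonated and the cross-conjugated enolate should be C-alkylated by the primary allylic bromide in an SN2 reaction.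

Step 4
Reactants: 6 (3E)-2,9-dimethyl-3-(pyrrolidin-1-yl)deca-3,8-dien-5-one; 5 prenyl bromide
Product: 7 (3E)-2,9-dimethyl-6-(3-methylbut-2-en-1-yl)-3-(pyrrolidin-1-yl)deca-3,8-dien-5-one
Conditions: LiN(iPr)2, THF, −78 °C; then 5, −78 °C → rt
Reagents that add atoms: none
Why: A second α'-enolate alkylation of the same type, in which the α'-CH2 is more acidic and more accessible than the γ-isopropyl methine, so the second prenyl group should enter at the same carbon (the future C6, no stereocentre because the two groups are identical).

Step 5
Reactants: 7 (3E)-2,9-dimethyl-6-(3-methylbut-2-en-1-yl)-3-(pyrrolidin-1-yl)deca-3,8-dien-5-one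
Product: 8 1-[(3E)-2,9-dimethyl-6-(3-methylbut-2-en-1-yl)-5-(trimethylsilyloxy)deca-3,5,8-trien-3-yl]pyrrolidine
Conditions: LiN(iPr)2, Me3SiCl (internal quench), THF, −78 → 0 °C; evaporate, dry pentane, filter under Ar; used crude
Reagents that add atoms: chlorotrimethylsilane, C[Si](C)(C)Cl
Why: α'-Deprotonation and O-silylation of a vinylogous amide, the standard preparation of 1-amino-3-siloxy-1,3-dienes, in which the internal quench traps the hindered enolate as it forms and the enol double bond is fixed toward C6 because the amine-bearing carbon is not enolised under kinetic conditions.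

Step 6
Reactants: 9 diethyl malonate (in excess); 5 prenyl bromide
Product: 10 diethyl 2-(3-methylbut-2-en-1-yl)propanedioate
Conditions: NaH, THF, 0 °C; then 5, 0 °C → rt
Reagents that add atoms: none
Why: Malonic ester alkylation, in which the sodium enolate displaces bromide from the primary allylic halide (SN2) and the excess of 9 suppresses dialkylation.

Step 7
Reactants: 10 diethyl 2-(3-methylbut-2-en-1-yl)propanedioate
Product: 11 2-(3-methylbut-2-en-1-yl)propanedioic acid
Conditions: LiOH·H2O, THF/H2O, rt; then cold 1 M HCl to pH 2, extraction without heating
Reagents that add atoms: lithium hydroxide, [Li+].[OH-]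
Why: Saponification of both esters under mild conditions, with cold acidification and no heating so that decarboxylation of the malonic acid and acid-mediated lactonisation onto the prenyl alkene should be avoided.

Step 8
Reactants: 11 2-(3-methylbut-2-en-1-yl)propanedioic acid
Product: 12 2-(3-methylbut-2-en-1-yl)propanedioyl dichloride (prenylmalonyl dichloride)
Conditions: (COCl)2, DMF (cat.), CH2Cl2, 0 °C → rt, Ar sweep; concentrate; used crude
Reagents that add atoms: oxalyl chloride, O=C(Cl)C(=O)Cl
Why: Vilsmeier-type activation converts both carboxylic acids to acyl chlorides with only gaseous by-products, and the argon sweep removes HCl so that the trisubstituted alkene should survive.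

Step 9
Reactants: 8 1-[(3E)-2,9-dimethyl-6-(3-methylbut-2-en-1-yl)-5-(trimethylsilyloxy)deca-3,5,8-trien-3-yl]pyrrolidine; 12 prenylmalonyl dichloride
Product: 15 colupulone, via acid chloride 13 (not isolated), via enaminotrione 14 (not isolated)
Conditions: 12 (1.0 equiv) added slowly to 8 and 2,6-lutidine (1.1 equiv), CH2Cl2 (high dilution), −78 → 0 °C; then 1 M aq. HCl, THF, rt; under Ar
Reagents that add atoms: water, O
Why: Proposed new method: diene 8 is a 1,3-C,C-dinucleophile in which the pyrrolidine nitrogen pushes electron density through C2 into the silyl enol ether terminus C6, so C6 should attack one acyl chloride of 12 (vinylogous Mukaiyama-type C-acylation with loss of Me3SiCl) to give vinylogous amide 13, whose enaminone α-carbon C2 then attacks the second acyl chloride and loses HCl to give the push-pull enaminotrione 14, and aqueous acid finally hydrolyses the exocyclic enamine carbon to the isobutyryl carbonyl. The closest known reaction types are the Effenberger-type annulation of ketone silyl enol ethers with malonyl dichloride to cyclohexane-1,3,5-triones, the C-acylation of tertiary enaminones by acid chlorides and the terminus-selective reactions of 1-amino-3-siloxy dienes with carbon electrophiles. The single ring closes as a 6-(enolexo)-exo-trig acylation at C2, or as a 6-(enolendo)-exo-trig acylation at C6 if C2 should react first; both are favoured and, because 12 is symmetric, both orders converge on 14. No lasting stereocentre is created, since C6 carries two identical prenyl groups and C4 is enolised in the product. The selectivity needed is regiochemical, C6 and not the isopropyl methine as the second nucleophilic carbon, and it is secured because the only enol silane of 8 points to C6 while the isobutyryl carbon is held at the enamine level and cannot enolise. C- over O-acylation is expected because O-acylated enaminones are themselves acyl donors and revert, and slow addition at high dilution favours ring closure over oligomerisation.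

**Compound list**

1 | 3-methylbut-1-yne | CC(C)C#C | starting material
2 | N-methoxy-N-methylacetamide | CC(=O)N(C)OC | starting material
3 | 5-methylhex-3-yn-2-one | CC(=O)C#CC(C)C | intermediate
4 | (3E)-5-methyl-4-(pyrrolidin-1-yl)hex-3-en-2-one | CC(C)/C(N1CCCC1)=C\C(C)=O | intermediate
5 | prenyl bromide (1-bromo-3-methylbut-2-ene) | CC(C)=CCBr | starting material
6 | (3E)-2,9-dimethyl-3-(pyrrolidin-1-yl)deca-3,8-dien-5-one | CC(C)/C(N1CCCC1)=C\C(=O)CCC=C(C)C | intermediate
7 | (3E)-2,9-dimethyl-6-(3-methylbut-2-en-1-yl)-3-(pyrrolidin-1-yl)deca-3,8-dien-5-one | CC(C)/C(N1CCCC1)=C\C(=O)C(CC=C(C)C)CC=C(C)C | intermediate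
8 | 1-[(3E)-2,9-dimethyl-6-(3-methylbut-2-en-1-yl)-5-(trimethylsilyloxy)deca-3,5,8-trien-3-yl]pyrrolidine | CC(C)/C(N1CCCC1)=C\C(O[Si](C)(C)C)=C(CC=C(C)C)CC=C(C)C | intermediate
9 | diethyl malonate | CCOC(=O)CC(=O)OCC | starting material
10 | diethyl 2-(3-methylbut-2-en-1-yl)propanedioate | CCOC(=O)C(CC=C(C)C)C(=O)OCC | intermediate
11 | 2-(3-methylbut-2-en-1-yl)propanedioic acid | CC(C)=CCC(C(=O)O)C(=O)O | intermediate
12 | 2-(3-methylbut-2-en-1-yl)propanedioyl dichloride | CC(C)=CCC(C(=O)Cl)C(=O)Cl | intermediate
13 | (6E)-8-methyl-2,4,4-tris(3-methylbut-2-en-1-yl)-3,5-dioxo-7-(pyrrolidin-1-yl)non-6-enoyl chloride (racemic at C2, not isolated) | CC(C)/C(N1CCCC1)=C\C(=O)C(CC=C(C)C)(CC=C(C)C)C(=O)C(CC=C(C)C)C(=O)Cl | intermediate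
14 | 2-[2-methyl-1-(pyrrolidin-1-yl)propylidene]-4,6,6-tris(3-methylbut-2-en-1-yl)cyclohexane-1,3,5-trione (exocyclic alkene geometry and C4 configuration undefined, not isolated) | CC(C)C(N1CCCC1)=C1C(=O)C(CC=C(C)C)C(=O)C(CC=C(C)C)(CC=C(C)C)C1=O | intermediate
15 | colupulone, 3,5-dihydroxy-2-(2-methylpropanoyl)-4,6,6-tris(3-methylbut-2-en-1-yl)cyclohexa-2,4-dien-1-one | CC(C)=CCC1=C(O)C(CC=C(C)C)(CC=C(C)C)C(=O)C(C(=O)C(C)C)=C1O | target

**Count and risks**

Total steps: 9. Longest linear sequence: 6 (steps 1, 2, 3, 4, 5, 9).

Step 9 (bears the label). What may go wrong: intermolecular acylation leading to oligomers, O-acylation to enol lactones that do not revert, or protodesilylation of the diene before the first C–C bond forms. The fallback uses known chemistry and gives up the annulation; it sets out from prenyl bromide 5. Phloroglucinol is C-acylated with isobutyryl chloride (AlCl3, nitrobenzene/CH2Cl2, Friedel–Crafts acylation) to give 2-methyl-1-(2,4,6-trihydroxyphenyl)propan-1-one (phlorisobutyrophenone) F1. F1 is then treated with three equivalents of 5 and NaOMe in MeOH at low temperature; this dearomatising C-prenylation of the acylphloroglucinol should give the target after chromatographic removal of under-alkylated, over-alkylated and O-alkylated material. The fallback comes back to the route at 15.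

Step 5. What may go wrong: slow or misdirected deprotonation at the fully substituted α'-carbon (competing removal of the γ-proton on the isopropyl side), or hydrolysis of the diene during handling. The fallback makes the quaternary carbon last and sets out from the mono-prenyl enaminone 6. Its unhindered α'-CH2 is deprotonated and silylated (LiN(iPr)2, Me3SiCl, THF, −78 °C) to give 1-[(3E)-2,9-dimethyl-5-(trimethylsilyloxy)deca-3,5,8-trien-3-yl]pyrrolidine F2. F2 is combined with 12 under the conditions of step 9; after hydrolysis the trione should tautomerise to the aromatic 2-methyl-1-[2,4,6-trihydroxy-3,5-bis(3-methylbut-2-en-1-yl)phenyl]propan-1-one (deoxycohumulone) F3. F3 is C-prenylated with 5 (NaOMe, MeOH, 0 °C) at one of its two equivalent prenyl-bearing ring carbons, the known last step toward this class of hop acids. The fallback comes back to the route at 15.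

Step 8. What may go wrong: addition of the HCl generated to the prenyl alkene, decarboxylation of the diacid, or loss of HCl from the dichloride to a chlorocarbonyl ketene. The fallback avoids free HCl and sets out from diacid 11. It is silylated with hexamethyldisilazane (CH2Cl2, rt) to give bis(trimethylsilyl) 2-(3-methylbut-2-en-1-yl)propanedioate F4. F4 is treated with oxalyl chloride and catalytic DMF in CH2Cl2 at 0 °C, a neutral silyl ester to acyl chloride conversion in which Me3SiCl, CO and CO2 are the only by-products. The fallback comes back to the route at 12.

**Further compounds**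

F1 | step 9 | 2-methyl-1-(2,4,6-trihydroxyphenyl)propan-1-one (phlorisobutyrophenone) | CC(C)C(=O)c1c(O)cc(O)cc1O
F2 | step 5 | 1-[(3E)-2,9-dimethyl-5-(trimethylsilyloxy)deca-3,5,8-trien-3-yl]pyrrolidine | CC(C)/C(N1CCCC1)=C\C(O[Si](C)(C)C)=CCC=C(C)C
F3 | step 5 | 2-methyl-1-[2,4,6-trihydroxy-3,5-bis(3-methylbut-2-en-1-yl)phenyl]propan-1-one (deoxycohumulone) | CC(C)C(=O)c1c(O)c(CC=C(C)C)c(O)c(CC=C(C)C)c1O
F4 | step 8 | bis(trimethylsilyl) 2-(3-methylbut-2-en-1-yl)propanedioate | CC(C)=CCC(C(=O)O[Si](C)(C)C)C(=O)O[Si](C)(C)C
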